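**Retrosynthetic overview**

1. Numbering: ring A (five-membered) = C1 (quaternary, Me), C2, C3, C4 (OH, i-Pr), C5 (H). Ring B (seven-membered) = C1, C5, C6 (OAng), C7, C8 (Me), C9, C10 (OH).
2. The bare dauc-8-ene ester 20 is oxygenated last, with O2 only: Schenck ene reaction (O on C8, 10α-H removed), hydroperoxide shift C8→C10, then titanium-mediated oxygen transfer give the 10α-OH and the 8α,9α-oxirane.
3. Before that: the C6 ester comes from angelic acid, the C4 carbinol from i-PrMgCl on a cyclopentanone, and ring B from ring-closing metathesis (C8=C9) of an allyl arm on C1 with a methallyl arm on C6.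
4. Key disconnection: ring A grows from a cyclobutanol (C1–C2–C3–C4) by semipinacol ring expansion of its 5,6-epoxide, with C1 shifting from C4 to C5. The enabling feature is the chain C4(O)–C5–C6(O) shared by rings A and B. It is an aldol pattern whose central carbon C5 is bonded to the quaternary C1, so a strained C4 carbinol, a C5–C6 oxirane and a good migrating group sit side by side.
5. Order of rings: four-membered ring (Wolff contraction; C1 set by asymmetric allylic alkylation) → ring A (step 9) → ring B (step 10) → oxirane (step 15).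

Key step: step 9

Assumption: the sense of induction of the two chiral ligands (steps 4 and 8) is assigned by analogy with related substrates. Both antipodes of each ligand are accessible, and the antipode that gives the drawn configuration is meant.

**Step 1**
Reactants: 1 cyclopentane-1,3-dione
Product: 2 2-diazocyclopentane-1,3-dione
Conditions: 4-AcNHC6H4SO2N3, Et3N, MeCN, 0 °C to rt
Reagents that add atoms: 4-acetamidobenzenesulfonyl azide CC(=O)Nc1ccc(cc1)S(=O)(=O)N=[N+]=[N-]
Why: Regitz diazo transfer to the doubly activated methylene of the 1,3-diketone should proceed under mild amine base and creates no stereocentre.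

**Step 2**
Reactants: 2 2-diazocyclopentane-1,3-dione; 3 prop-2-en-1-ol
Product: 5 prop-2-enyl 2-oxocyclobutane-1-carboxylate, via acylketene 4 (not isolated)
Conditions: toluene, 140 °C (sealed tube)
Reagents that add atoms: none
Why: Thermal Wolff rearrangement of the cyclic 2-diazo-1,3-diketone should contract the ring to the acylketene, which the alcohol traps as the β-keto ester, whose labile α-centre is left undefined.

**Step 3**
Reactants: 5 prop-2-enyl 2-oxocyclobutane-1-carboxylate
Product: 6 prop-2-enyl 1-methyl-2-oxocyclobutane-1-carboxylate (racemic)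
Conditions: MeI, K2CO3, acetone, 50 °C
Reagents that add atoms: iodomethane CI
Why: C-alkylation of the stabilised β-keto ester enolate should give the racemic quaternary ester, whose configuration is erased in the next step.

**Step 4**
Reactants: 6 prop-2-enyl 1-methyl-2-oxocyclobutane-1-carboxylate
Product: 7 (R)-2-methyl-2-(prop-2-enyl)cyclobutan-1-one
Conditions: Pd2(dba)3 (2.5 mol %), (R)-(CF3)3-t-Bu-PHOX (6 mol %), toluene, 20 °C
Reagents that add atoms: none
Why: Decarboxylative asymmetric allylic alkylation (Tsuji–Trost type) with a zerovalent palladium catalyst passes through an achiral enolate on a chiral allylpalladium fragment, so the ligand alone should set the quaternary centre C1 as (R) from the racemate.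

**Step 5**
Reactants: 8 3-chloro-2-methylprop-1-ene; 9 ethynylmagnesium bromide
Product: 10 2-methylpent-1-en-4-yne
Conditions: CuCl (5 mol %), THF, 0 to 50 °C
Reagents that add atoms: none
Why: Copper-catalysed allylation of the alkynyl Grignard reagent should give the skipped enyne, since direct and allylically transposed substitution of the methallyl chloride lead to the same product.

**Step 6**
Reactants: 10 2-methylpent-1-en-4-yne
Product: 12 (1E)-1-iodo-4-methylpenta-1,4-diene, via alkenylzirconocene 11 (not isolated)
Conditions: Cp2Zr(H)Cl, CH2Cl2, rt; then I2, 0 °C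
Reagents that add atoms: iodine II
Why: Hydrozirconation adds Zr–H syn and terminally to the alkyne faster than to the 1,1-disubstituted alkene, and iodinolysis with retention should give the (E)-iodide.

**Step 7**
Reactants: 12 (1E)-1-iodo-4-methylpenta-1,4-diene; 7 (R)-2-methyl-2-(prop-2-enyl)cyclobutan-1-one
Product: 14 (2R)-2-methyl-1-[(1E)-4-methylpenta-1,4-dienyl]-2-(prop-2-enyl)cyclobutan-1-ol (both carbinol epimers), via alkenyllithium 13 (not isolated)
Conditions: t-BuLi (2 equiv), Et2O, −78 °C; then 7, −78 °C; then H2O
Reagents that add atoms: none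
Why: Iodine–lithium exchange with retention of alkene geometry followed by 1,2-addition to the strained ketone should give the tertiary allylic alcohol, whose new carbinol centre (C4) needs no control because it becomes the carbonyl carbon in step 9.

**Step 8**
Reactants: 14 (2R)-2-methyl-1-[(1E)-4-methylpenta-1,4-dienyl]-2-(prop-2-enyl)cyclobutan-1-ol
Product: 15 (2R)-2-methyl-1-[(2R,3S)-3-(2-methylprop-2-enyl)oxiran-2-yl]-2-(prop-2-enyl)cyclobutan-1-ol (both carbinol epimers)
Conditions: Hf(Ot-Bu)4 (10 mol %), C2-symmetric bis-hydroxamic acid ligand from trans-cyclohexane-1,2-diamine (12 mol %), PhC(CH3)2OOH, toluene, 0 °C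
Reagents that add atoms: cumene hydroperoxide CC(C)(OO)c1ccccc1
Why: Hydroxyl-directed catalytic asymmetric epoxidation of a tertiary allylic alcohol binds the substrate through its alkoxide, which should single out the allylic E-alkene over the two remote alkenes, while the ligand selects the C5-Re/C6-Si face and so sets C5 and C6 in both carbinol epimers.

**Step 9**
Reactants: 15 (2R)-2-methyl-1-[(2R,3S)-3-(2-methylprop-2-enyl)oxiran-2-yl]-2-(prop-2-enyl)cyclobutan-1-ol
Product: 16 (2S,3R)-2-[(1S)-1-hydroxy-3-methylbut-3-enyl]-3-methyl-3-(prop-2-enyl)cyclopentan-1-one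
Conditions: BF3·OEt2 (0.3 equiv), CH2Cl2, −78 to −40 °C
Reagents that add atoms: none
Why: Coordination of BF3 to the oxirane oxygen weakens the C5–O bond, and the cyclobutane bond C4–C1 standing antiperiplanar to it shifts to C5 while the carbinol oxygen becomes the C4 carbonyl group, a semipinacol rearrangement of a 2,3-epoxy alcohol whose closest known type is the Lewis-acid ring expansion of 1-oxiranylcyclobutanols to 2-(1-hydroxyalkyl)cyclopentanones. No ring is closed by cyclisation: the four-membered ring C1–C2–C3–C4 takes up C5 by a 1,2-shift and becomes ring A, driven by release of cyclobutane and oxirane strain. C5 is formed with inversion because C1 attacks anti to the departing oxygen, C6 keeps the configuration of the epoxide and now carries the free hydroxyl, and C1 migrates with retention, so the E geometry of the alkene and the face chosen in step 8 should translate into the (5S,6S) pattern with the C6 arm trans to the allyl arm. Three selectivities are needed: opening at C5 and not at C6 (only C5–O cleavage is pushed by the adjacent carbinol and taps the ring strain), migration of the quaternary C1 and not of the C3 methylene (higher migratory aptitude of the more substituted carbon), and survival of two isolated alkenes (low temperature, substoichiometric Lewis acid). In one operation the step forges the most congested bond of the target (quaternary C1 to tertiary C5), brings ring A to its final size and leaves oxygen on exactly the two carbons, C4 and C6, that carry it in the target.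

**Step 10**
Reactants: 16 (2S,3R)-2-[(1S)-1-hydroxy-3-methylbut-3-enyl]-3-methyl-3-(prop-2-enyl)cyclopentan-1-one
Product: 17 (3aR,8S,8aS)-8-hydroxy-3a,6-dimethyl-3,3a,4,7,8,8a-hexahydroazulen-1(2H)-one
Conditions: second-generation Grubbs catalyst (5 mol %), CH2Cl2 (0.005 M), reflux
Reagents that add atoms: none
Why: Ring-closing metathesis should start at the monosubstituted allyl arm and close on the methallyl arm to give the trisubstituted C8=C9 alkene of ring B, the trans ring fusion being fixed by the existing C1 and C5 centres.

**Step 11**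
Reactants: 17 (3aR,8S,8aS)-8-hydroxy-3a,6-dimethyl-3,3a,4,7,8,8a-hexahydroazulen-1(2H)-one
Product: 18 jaeschkeanadiol (dauc-8-ene-4β,6α-diol; 1β-Me, 5α-H)
Conditions: i-PrMgCl (3 equiv), LaCl3·2LiCl (1 equiv), THF, 0 °C; then H2O
Reagents that add atoms: isopropylmagnesium chloride CC(C)[Mg]Cl
Why: Lanthanide-salt-promoted Grignard 1,2-addition suppresses enolisation and β-hydride reduction, and attack on the α face of ring A, opposite to the β-oriented C1 methyl group and C5–C6 bond, should set C4 with the hydroxyl group β.

**Step 12**
Reactants: 18 jaeschkeanadiol; 19 angelic acid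
Product: 20 6-O-angeloyljaeschkeanadiol (6α-angeloyloxydauc-8-en-4β-ol)
Conditions: 19, 2,4,6-Cl3C6H2COCl, Et3N, toluene, rt; then 18, 80 °C
Reagents that add atoms: none
Why: Yamaguchi-type mixed-anhydride esterification without nucleophilic catalyst should acylate only the secondary equatorial 6α-hydroxyl (the 4β-hydroxyl is tertiary) and keep the Z geometry of the angelate.

**Step 13**
Reactants: 20 6-O-angeloyljaeschkeanadiol
Product: 21 6α-angeloyloxy-8α-hydroperoxydauc-9-en-4β-ol
Conditions: O2, tetraphenylporphyrin (cat.), visible light, CH2Cl2, −20 °C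
Reagents that add atoms: dioxygen O=O
Why: In the Schenck ene reaction singlet oxygen should approach C8=C9 from the α face (the β face is screened by the axial C1 methyl group), bind to C8 and remove the axial 10α-hydrogen on the more crowded ring side of the alkene, the C7 hydrogens being deactivated by the neighbouring acyloxy group and the angelate alkene by its ester.

**Step 14**
Reactants: 21 6α-angeloyloxy-8α-hydroperoxydauc-9-en-4β-ol
Product: 22 6α-angeloyloxy-10α-hydroperoxydauc-8-en-4β-ol
Conditions: CHCl3, di-tert-butyl hyponitrite (cat.), 40 °C, dark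
Reagents that add atoms: none
Why: The Schenck rearrangement (suprafacial 1,3-shift in the allylperoxyl radical chain) should move the hydroperoxy group from tertiary C8 to secondary C10 on the same α face, driven by formation of the trisubstituted alkene as in the 5α-to-7α shift of steroidal allylic hydroperoxides.

**Step 15**
Reactants: 22 6α-angeloyloxy-10α-hydroperoxydauc-8-en-4β-ol
Product: 23 target
Conditions: Ti(Oi-Pr)4 (10 mol %), 4 Å molecular sieves, CH2Cl2, −20 °C
Reagents that add atoms: none
Why: Titanium-alkoxide-mediated oxygen transfer from an allylic hydroperoxide to the alkene of the titanium-bound allylic alcohol is a hydroxyl-directed epoxidation, so the distal oxygen should be delivered syn to the 10α-oxygen and give the 8α,9α-oxirane together with the free 10α-hydroxyl.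

**Compound list**

1 | cyclopentane-1,3-dione | O=C1CCC(=O)C1 | starting material
2 | 2-diazocyclopentane-1,3-dione | [N-]=[N+]=C1C(=O)CCC1=O | intermediate
3 | prop-2-en-1-ol (allyl alcohol) | C=CCO | starting material
4 | 2-(oxomethylidene)cyclobutan-1-one (acylketene, not isolated) | O=C=C1CCC1=O | intermediate
5 | prop-2-enyl 2-oxocyclobutane-1-carboxylate | C=CCOC(=O)C1CCC1=O | intermediate
6 | prop-2-enyl 1-methyl-2-oxocyclobutane-1-carboxylate (racemic) | C=CCOC(=O)C1(C)CCC1=O | intermediate
7 | (R)-2-methyl-2-(prop-2-enyl)cyclobutan-1-one | O=C1CC[C@]1(C)CC=C | intermediate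
8 | 3-chloro-2-methylprop-1-ene | C=C(C)CCl | starting material
9 | ethynylmagnesium bromide | C#C[Mg]Br | starting material
10 | 2-methylpent-1-en-4-yne | C=C(C)CC#C | intermediate
11 | chlorobis(cyclopentadienyl)[(1E)-4-methylpenta-1,4-dienyl]zirconium (not isolated) | C=C(C)C/C=C/[Zr](Cl)(C1C=CC=C1)C1C=CC=C1 | intermediate
12 | (1E)-1-iodo-4-methylpenta-1,4-diene | C=C(C)C/C=C/I | intermediate
13 | [(1E)-4-methylpenta-1,4-dienyl]lithium (not isolated) | [Li]/C=C/CC(C)=C | intermediate
14 | (2R)-2-methyl-1-[(1E)-4-methylpenta-1,4-dienyl]-2-(prop-2-enyl)cyclobutan-1-ol (carbinol centre: both epimers) | C=C(C)C/C=C/C1(O)CC[C@]1(C)CC=C | intermediate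
15 | (2R)-2-methyl-1-[(2R,3S)-3-(2-methylprop-2-enyl)oxiran-2-yl]-2-(prop-2-enyl)cyclobutan-1-ol (carbinol centre: both epimers) | C=C(C)C[C@@H]1O[C@H]1C2(O)CC[C@]2(C)CC=C | intermediate
16 | (2S,3R)-2-[(1S)-1-hydroxy-3-methylbut-3-enyl]-3-methyl-3-(prop-2-enyl)cyclopentan-1-one | O[C@@H](CC(C)=C)[C@H]1C(=O)CC[C@]1(C)CC=C | intermediate
17 | (3aR,8S,8aS)-8-hydroxy-3a,6-dimethyl-3,3a,4,7,8,8a-hexahydroazulen-1(2H)-one (trans-fused) | O[C@H]1CC(C)=CC[C@@]2(C)CCC(=O)[C@H]12 | intermediate
18 | jaeschkeanadiol, dauc-8-ene-4β,6α-diol (1β-Me, 5α-H) | O[C@H]1CC(C)=CC[C@@]2(C)CC[C@@](O)(C(C)C)[C@H]12 | intermediate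
19 | angelic acid, (Z)-2-methylbut-2-enoic acid | C/C=C(/C)C(=O)O | starting material
20 | 6-O-angeloyljaeschkeanadiol | C/C=C(/C)C(=O)O[C@H]1CC(C)=CC[C@@]2(C)CC[C@@](O)(C(C)C)[C@H]12 | intermediate
21 | 6α-angeloyloxy-8α-hydroperoxydauc-9-en-4β-ol | C/C=C(/C)C(=O)O[C@H]1C[C@@](C)(OO)C=C[C@@]2(C)CC[C@@](O)(C(C)C)[C@H]12 | intermediate
22 | 6α-angeloyloxy-10α-hydroperoxydauc-8-en-4β-ol | C/C=C(/C)C(=O)O[C@H]1CC(C)=C[C@@H](OO)[C@@]2(C)CC[C@@](O)(C(C)C)[C@H]12 | intermediate
23 | 6α-angeloyloxy-8α,9α-epoxydaucane-4β,10α-diol | C/C=C(/C)C(=O)O[C@H]1C[C@@]2(C)O[C@H]2[C@@H](O)[C@@]2(C)CC[C@@](O)(C(C)C)[C@H]12 | target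

**Step count**

- Total step count: 15.
- Longest linear sequence: 13 (steps 1–4 and 7–15).

**Steps most likely to fail**

**Step 13.**
- Process at risk: loss of regiocontrol in the ene reaction. A hydrogen of the C8 methyl group or of C7 may be abstracted in place of the 10α-hydrogen, which would put oxygen on C9.
- The fallback sets out from 20 and comes back to the route at 23.
- Allylic oxidation of the C10 methylene with Rh2(cap)4 and t-BuOOH should give the 10-oxo enone F7.
- Luche reduction (NaBH4, CeCl3·7H2O, MeOH) should deliver hydride from the open α face to give the 10β-alcohol F8.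
- Mitsunobu inversion with 4-nitrobenzoic acid, PPh3 and diisopropyl azodicarboxylate should give the 10α-(4-nitrobenzoate) F9.
- K2CO3 in MeOH at 0 °C should cleave only this activated ester to the 10α-allylic alcohol F10.
- Hydroxyl-directed epoxidation with VO(acac)2 and t-BuOOH should then give 23.

**Step 8.**
- Process at risk: poor facial selectivity for one of the two carbinol epimers (mismatched pairing) and slow turnover at the hindered tertiary alkoxide.
- The fallback sets out from 7 (with 10 as the second component) and comes back at 16. Ring A still arises from the four-membered ring.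
- Deprotonation of 10 with n-BuLi and addition to 7 should give the alkynylcyclobutanol F1.
- (4-CF3C6H4)3PAuCl with AgSbF6 (a monovalent gold catalyst) should activate the alkyne and trigger ring expansion with migration of C1 to the (E)-alkylidenecyclopentanone F2.
- Copper-catalysed asymmetric conjugate borylation (CuCl, NaOt-Bu, Josiphos-type ligand, B2pin2, MeOH) should place boron on C6 under ligand control. C5 is protonated and equilibrated to the trans arrangement, giving the β-boryl ketone F3.
- Oxidation with NaBO3 with retention should give 16.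

**Step 11.**
- Process at risk: enolisation at C5 with epimerisation to the cis-fused ketone, β-hydride reduction by the branched Grignard reagent, or retro-aldol opening of ring B through the 6-alkoxide.
- The fallback sets out from 17 and comes back at 18.
- Silylation (Et3SiCl, imidazole) should give the triethylsilyl ether F4.
- The smaller, non-reducing 2-propenyllithium with CeCl3 should add from the α face to give the isopropenyl carbinol F5.
- Hydrogenation with RhCl(PPh3)3 and H2 should saturate only the 1,1-disubstituted alkene to the silylated diol F6.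
- Bu4NF should then release 18.

**Further compounds**

F1 | step 8 | (2R)-2-methyl-1-(4-methylpent-4-en-1-ynyl)-2-(prop-2-enyl)cyclobutan-1-ol (both carbinol epimers) | C=C(C)CC#CC1(O)CC[C@]1(C)CC=C
F2 | step 8 | (2E,3R)-3-methyl-2-(3-methylbut-3-enylidene)-3-(prop-2-enyl)cyclopentan-1-one | C=C(C)C/C=C1/C(=O)CC[C@]1(C)CC=C
F3 | step 8 | (2R,3R)-3-methyl-2-[3-methyl-1-(4,4,5,5-tetramethyl-1,3,2-dioxaborolan-2-yl)but-3-enyl]-3-(prop-2-enyl)cyclopentan-1-one (boron in the place of the 6-hydroxyl of 16) | CC1(C)OB(OC1(C)C)[C@@H](CC(C)=C)[C@H]1C(=O)CC[C@]1(C)CC=C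
F4 | step 11 | triethylsilyl ether of 17 | CC[Si](CC)(CC)O[C@H]1CC(C)=CC[C@@]2(C)CCC(=O)[C@H]12
F5 | step 11 | 6α-triethylsilyloxydauca-8,11-dien-4β-ol (isopropenyl carbinol) | CC[Si](CC)(CC)O[C@H]1CC(C)=CC[C@@]2(C)CC[C@@](O)(C(C)=C)[C@H]12
F6 | step 11 | 6-O-triethylsilyljaeschkeanadiol | CC[Si](CC)(CC)O[C@H]1CC(C)=CC[C@@]2(C)CC[C@@](O)(C(C)C)[C@H]12
F7 | step 13 | 6α-angeloyloxy-4β-hydroxydauc-8-en-10-one | C/C=C(/C)C(=O)O[C@H]1CC(C)=CC(=O)[C@@]2(C)CC[C@@](O)(C(C)C)[C@H]12
F8 | step 13 | 6α-angeloyloxydauc-8-ene-4β,10β-diol | C/C=C(/C)C(=O)O[C@H]1CC(C)=C[C@H](O)[C@@]2(C)CC[C@@](O)(C(C)C)[C@H]12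
F9 | step 13 | 6α-angeloyloxy-10α-(4-nitrobenzoyloxy)dauc-8-en-4β-ol | C/C=C(/C)C(=O)O[C@H]1CC(C)=C[C@@H](OC(=O)c3ccc(cc3)[N+](=O)[O-])[C@@]2(C)CC[C@@](O)(C(C)C)[C@H]12
F10 | step 13 | 6α-angeloyloxydauc-8-ene-4β,10α-diol | C/C=C(/C)C(=O)O[C@H]1CC(C)=C[C@@H](O)[C@@]2(C)CC[C@@](O)(C(C)C)[C@H]12
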